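**Strategy.** The ten-membered carbocycle (ring A, C1–C10) is closed last at C5–C6 by a Nozaki–Hiyama–Kishi reaction. The step exploits the fact that C6 is at once the allylic carbinol next to the (E)-C4=C5 alkene and the alkyl-oxygen carbon of the butenolide (ring B, C6–C7=C11–C12–O). An (E)-alkenyl iodide at C5 adds to a C6 aldehyde held cis to a C12 methyl ester on the tetrasubstituted C7=C11 alkene, and the resulting alkoxide lactonises at once. One operation gives ring A, the C6 stereocentre and ring B. The open-chain precursor arises from a 2-silyl-3,4-disubstituted furan (masked Z-formylacrylate) and an iodo-1,2-diketone.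

Key step: step 16

Remark on numbering: germacranolide numbering is used (C1 ketone, C4=C5, C6 lactone carbinol, C7=C11, C8 methacrylate, C10 acetate, C12 lactone carbonyl, C13 acetoxymethyl); the target is (6R,8S,10R) with an (E)-C4=C5 alkene.
Assumption: in copper–bis(oxazoline) Mukaiyama aldols of chelating 1,2-dicarbonyl compounds the (S,S)-tert-butyl ligand directs attack to the si face of the methyl ketone, so the (R,R)-ligand is chosen for 10R; if the sense were opposite, the enantiomeric ligand would be used.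
Remark: the lactol carbon of compound 24 is carried as a mixture of epimers, which converge in step 15.

**Step 1**
Reactants: 1 furan-3-ylmethanol
Product: 2 tert-butyl(furan-3-ylmethoxy)dimethylsilane
Conditions: TBSCl, imidazole, DMF, 0 °C to rt
Reagents that add atoms: tert-butyldimethylsilyl chloride CC(C)(C)[Si](C)(C)Cl
Why: Silylation of the primary alcohol supplies the silicon that migrates in step 2.

**Step 2**
Reactants: 2 tert-butyl(furan-3-ylmethoxy)dimethylsilane
Product: 4 [2-(tert-butyldimethylsilyl)furan-3-yl]methanol, via 2-lithiofuran silyl ether 3 (not isolated)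
Conditions: n-BuLi, HMPA, THF, −78 °C to rt; then H2O
Reagents that add atoms: none
Why: Lithiation at C2 of the furan followed by retro-[1,4]-Brook (O to C) silyl migration, driven by formation of the lithium alkoxide, should put silicon on the future C12.

**Step 3**
Reactants: 4 [2-(tert-butyldimethylsilyl)furan-3-yl]methanol; 5 N-methoxy-N-methylacetamide
Product: 7 1-[5-(tert-butyldimethylsilyl)-4-(hydroxymethyl)furan-3-yl]ethan-1-one, via dilithio alkoxide 6 (not isolated)
Conditions: n-BuLi (2.2 equiv), DME, 0 °C; then 5, −78 °C to 0 °C; then H2O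
Reagents that add atoms: none
Why: Alkoxide-directed ortho-lithiation at C4 (C2 is blocked by the bulky silyl group) and Weinreb amide acylation, whose chelated adduct stops at the ketone, should install C8 and C9.

**Step 4**
Reactants: 7 1-[5-(tert-butyldimethylsilyl)-4-(hydroxymethyl)furan-3-yl]ethan-1-one
Product: 8 [4-acetyl-2-(tert-butyldimethylsilyl)furan-3-yl]methyl acetate
Conditions: Ac2O, pyridine, DMAP (cat.), CH2Cl2, 0 °C to rt
Reagents that add atoms: acetic anhydride CC(=O)OC(C)=O
Why: DMAP-catalysed acetylation of the primary alcohol installs the C13 acetate of the target early.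

**Step 5**
Reactants: 8 [4-acetyl-2-(tert-butyldimethylsilyl)furan-3-yl]methyl acetate
Product: 9 {2-(tert-butyldimethylsilyl)-4-[1-(trimethylsilyloxy)ethenyl]furan-3-yl}methyl acetate
Conditions: TMSOTf, Et3N, CH2Cl2, 0 °C
Reagents that add atoms: trimethylsilyl trifluoromethanesulfonate C[Si](C)(C)OS(=O)(=O)C(F)(F)F
Why: Soft enolisation of the methyl ketone, the most readily enolised site, gives the silyl enol ether that serves as Mukaiyama donor.

**Step 6**
Reactants: 10 prop-2-yn-1-ol
Product: 12 (E)-3-iodo-2-methylprop-2-en-1-ol, via alkenylalane 11 (not isolated)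
Conditions: Me3Al (3 equiv), Cp2ZrCl2 (0.25 equiv), CH2Cl2, 0 °C to rt; then I2, THF, −30 °C to 0 °C; then H2O
Reagents that add atoms: trimethylaluminium C[Al](C)C; iodine II
Why: Negishi zirconium-catalysed carboalumination adds methyl and aluminium syn across the alkyne with methyl at the internal carbon, and iodinolysis with retention fixes the (E)-iodoalkene (C4, C5, C15).

**Step 7**
Reactants: 12 (E)-3-iodo-2-methylprop-2-en-1-ol
Product: 13 (E)-3-bromo-1-iodo-2-methylprop-1-ene
Conditions: CBr4, PPh3, CH2Cl2, 0 °C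
Reagents that add atoms: carbon tetrabromide BrC(Br)(Br)Br
Why: Appel bromination of the allylic alcohol under neutral conditions leaves the alkenyl iodide untouched.

**Step 8**
Reactants: 14 3,3-dimethoxybutan-2-one; 13 (E)-3-bromo-1-iodo-2-methylprop-1-ene
Product: 16 (E)-7-iodo-2,2-dimethoxy-6-methylhept-6-en-3-one, via lithium enolate 15 (not isolated)
Conditions: LiN(i-Pr)2, THF, −78 °C; then 13, −78 °C to −20 °C
Reagents that add atoms: none
Why: The ketone has a single enolisable side, so its lithium enolate should be alkylated by the allylic bromide (enolate SN2 alkylation) to join C2 to C3.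

**Step 9**
Reactants: 16 (E)-7-iodo-2,2-dimethoxy-6-methylhept-6-en-3-one
Product: 17 (E)-7-iodo-6-methylhept-6-ene-2,3-dione
Conditions: TFA, H2O, CH2Cl2, 0 °C to rt
Reagents that add atoms: water O
Why: Acid hydrolysis of the dimethyl ketal unveils the 1,2-diketone (C10 and C1 carbonyls).

**Step 10**
Reactants: 9 {2-(tert-butyldimethylsilyl)-4-[1-(trimethylsilyloxy)ethenyl]furan-3-yl}methyl acetate; 17 (E)-7-iodo-6-methylhept-6-ene-2,3-dione
Product: 19 {2-(tert-butyldimethylsilyl)-4-[(3R,7E)-3-hydroxy-8-iodo-3,7-dimethyl-4-oxooct-7-enoyl]furan-3-yl}methyl acetate, via trimethylsilyl ether 18 (not isolated)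
Conditions: [Cu((R,R)-t-Bu-box)](OTf)2 (10 mol%), THF, −78 °C; then 1 M HCl, THF, 0 °C
Reagents that add atoms: none
Why: Copper–bis(oxazoline)-catalysed Mukaiyama aldol in which the diketone chelates divalent copper and the enol silane attacks the less hindered methyl ketone carbonyl (C10) on the face left open by the tert-butyl groups, which should set 10R, before acid removes the transferred silyl group.

**Step 11**
Reactants: 19 {2-(tert-butyldimethylsilyl)-4-[(3R,7E)-3-hydroxy-8-iodo-3,7-dimethyl-4-oxooct-7-enoyl]furan-3-yl}methyl acetate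
Product: 20 {2-(tert-butyldimethylsilyl)-4-[(1S,3R,7E)-1,3-dihydroxy-8-iodo-3,7-dimethyl-4-oxooct-7-en-1-yl]furan-3-yl}methyl acetate
Conditions: RuCl[(S,S)-TsDPEN](p-cymene) (2 mol%), HCO2H–Et3N (5:2), EtOAc, rt
Reagents that add atoms: none
Why: Noyori-type asymmetric transfer hydrogenation in which the divalent ruthenium hydride reduces the heteroaryl ketone through its CH/π-stabilised transition state, the (S,S)-catalyst giving 8S under reagent control, while the dialkyl C1 ketone next to the fully substituted C10 should stay untouched.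

**Step 12**
Reactants: 20 {2-(tert-butyldimethylsilyl)-4-[(1S,3R,7E)-1,3-dihydroxy-8-iodo-3,7-dimethyl-4-oxooct-7-en-1-yl]furan-3-yl}methyl acetate
Product: 21 (1S,3R,7E)-1-[4-(acetoxymethyl)-5-(tert-butyldimethylsilyl)furan-3-yl]-3-hydroxy-8-iodo-3,7-dimethyl-4-oxooct-7-en-1-yl 2-methylprop-2-enoate
Conditions: methacrylic anhydride, Et3N, DMAP (cat.), CH2Cl2, 0 °C
Reagents that add atoms: methacrylic anhydride CC(=C)C(=O)OC(=O)C(C)=C
Why: DMAP-catalysed acylation should occur at the secondary C8 hydroxyl in preference to the tertiary C10 hydroxyl.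

**Step 13**
Reactants: 21 (1S,3R,7E)-1-[4-(acetoxymethyl)-5-(tert-butyldimethylsilyl)furan-3-yl]-3-hydroxy-8-iodo-3,7-dimethyl-4-oxooct-7-en-1-yl 2-methylprop-2-enoate
Product: 22 (1S,3R,7E)-3-acetoxy-1-[4-(acetoxymethyl)-5-(tert-butyldimethylsilyl)furan-3-yl]-8-iodo-3,7-dimethyl-4-oxooct-7-en-1-yl 2-methylprop-2-enoate
Conditions: Ac2O, DMAP, Et3N, CH2Cl2, 40 °C
Reagents that add atoms: acetic anhydride CC(=O)OC(C)=O
Why: Forcing DMAP-mediated acetylation should esterify the remaining tertiary C10 hydroxyl without touching its configuration.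

**Step 14**
Reactants: 22 (1S,3R,7E)-3-acetoxy-1-[4-(acetoxymethyl)-5-(tert-butyldimethylsilyl)furan-3-yl]-8-iodo-3,7-dimethyl-4-oxooct-7-en-1-yl 2-methylprop-2-enoate
Product: 24 (1S,3R,7E)-3-acetoxy-1-[4-(acetoxymethyl)-2-hydroxy-5-oxo-2,5-dihydrofuran-3-yl]-8-iodo-3,7-dimethyl-4-oxooct-7-en-1-yl 2-methylprop-2-enoate, via open-chain silyl ester 23 (not isolated)
Conditions: O2, hν (visible), tetraphenylporphyrin (cat.), CH2Cl2, −78 °C; then H2O, THF, rt
Reagents that add atoms: oxygen O=O
Why: Furan photooxygenation in which singlet oxygen adds [4+2] to the electron-rich furan (much faster than to the iodoalkene or the methacrylate) and the silyl group shifts from C12 to oxygen in the endoperoxide, so that C12 becomes the carboxyl carbon and C6 the aldehyde, before hydrolysis of the silyl ester gives the hydroxybutenolide.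

**Step 15**
Reactants: 24 (1S,3R,7E)-3-acetoxy-1-[4-(acetoxymethyl)-2-hydroxy-5-oxo-2,5-dihydrofuran-3-yl]-8-iodo-3,7-dimethyl-4-oxooct-7-en-1-yl 2-methylprop-2-enoate
Product: 25 methyl (2Z,4S,6R,10E)-6-acetoxy-2-(acetoxymethyl)-3-formyl-11-iodo-6,10-dimethyl-4-[(2-methylprop-2-enoyl)oxy]-7-oxoundeca-2,10-dienoate
Conditions: MeI, KHCO3, DMF, 0 °C to rt
Reagents that add atoms: iodomethane CI
Why: The pseudo-acid opens to its carboxylate in mild base, and carboxylate O-alkylation with iodomethane should trap the open Z-formyl methyl ester.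

**Step 16**
Reactants: 25 methyl (2Z,4S,6R,10E)-6-acetoxy-2-(acetoxymethyl)-3-formyl-11-iodo-6,10-dimethyl-4-[(2-methylprop-2-enoyl)oxy]-7-oxoundeca-2,10-dienoate
Product: 27 target germacranolide CNP0115165.1 (6R,8S,10R; ring A with C1 ketone, 10-acetoxy-10-methyl, 8-methacrylate and (E)-C4=C5; ring B the 13-acetoxy-7(11)-en-12,6-olide), via chromium alkoxide 26 (not isolated)
Conditions: CrCl2 (10 equiv), NiCl2 (0.1 equiv), DMSO–THF, rt, slow addition to 0.002 M; then H2O
Reagents that add atoms: none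
Why: Nozaki–Hiyama–Kishi macrocyclisation in which zerovalent nickel (from NiCl2 and CrCl2) inserts into the C5–I bond with retention of the (E)-geometry, the alkenyl group passes to trivalent chromium and adds to the C6 aldehyde, the closest known reaction type being the nickel/chromium-mediated alkenyl iodide–aldehyde closure of medium carbocycles. Ring A closes in a 10-exo-trig addition to the aldehyde carbonyl and ring B in a 5-exo-trig attack of the C6 chromium alkoxide on the cis C12 methyl ester, which releases methanol. The new C6 stereocentre is controlled by C8: with H8 eclipsing C7=C11 (allylic strain against the C13 acetoxymethyl group) the C9 tether lies on one face and should deliver C5 to that face of the aldehyde, which is twisted away from the cis ester, and rotation into the lactone plane then gives 6R with O6 and O8 cis. The step needs chemoselectivity for the aldehyde over the C1 ketone and the four esters, secured by the low carbonyl reactivity of alkenylchromium reagents, and it needs ring closure to outrun oligomerisation, secured by high dilution and by the rigid Z-enal ester and (E)-alkene units.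

**Compound list**
1 | furan-3-ylmethanol | OCc1ccoc1 | starting material
2 | tert-butyl(furan-3-ylmethoxy)dimethylsilane | CC(C)(C)[Si](C)(C)OCc1ccoc1 | intermediate
3 | tert-butyl[(2-lithiofuran-3-yl)methoxy]dimethylsilane | [Li]c1occc1CO[Si](C)(C)C(C)(C)C | intermediate
4 | [2-(tert-butyldimethylsilyl)furan-3-yl]methanol | OCc1ccoc1[Si](C)(C)C(C)(C)C | intermediate
5 | N-methoxy-N-methylacetamide | CC(=O)N(C)OC | starting material
6 | lithium [2-(tert-butyldimethylsilyl)-4-lithiofuran-3-yl]methanolate | [Li]OCc1c([Li])coc1[Si](C)(C)C(C)(C)C | intermediate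
7 | 1-[5-(tert-butyldimethylsilyl)-4-(hydroxymethyl)furan-3-yl]ethan-1-one | CC(=O)c1coc([Si](C)(C)C(C)(C)C)c1CO | intermediate
8 | [4-acetyl-2-(tert-butyldimethylsilyl)furan-3-yl]methyl acetate | CC(=O)OCc1c(C(C)=O)coc1[Si](C)(C)C(C)(C)C | intermediate
9 | {2-(tert-butyldimethylsilyl)-4-[1-(trimethylsilyloxy)ethenyl]furan-3-yl}methyl acetate | CC(=O)OCc1c(C(=C)O[Si](C)(C)C)coc1[Si](C)(C)C(C)(C)C | intermediate
10 | prop-2-yn-1-ol | C#CCO | starting material
11 | dimethylaluminium (E)-3-(dimethylalumanyl)-2-methylprop-2-en-1-olate | C[Al](C)OC/C(C)=C/[Al](C)C | intermediate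
12 | (E)-3-iodo-2-methylprop-2-en-1-ol | OC/C(C)=C/I | intermediate
13 | (E)-3-bromo-1-iodo-2-methylprop-1-ene | BrC/C(C)=C/I | intermediate
14 | 3,3-dimethoxybutan-2-one | CC(=O)C(C)(OC)OC | starting material
15 | lithium 3,3-dimethoxybut-1-en-2-olate | [Li]OC(=C)C(C)(OC)OC | intermediate
16 | (E)-7-iodo-2,2-dimethoxy-6-methylhept-6-en-3-one | CC(OC)(OC)C(=O)CC/C(C)=C/I | intermediate
17 | (E)-7-iodo-6-methylhept-6-ene-2,3-dione | CC(=O)C(=O)CC/C(C)=C/I | intermediate
18 | {2-(tert-butyldimethylsilyl)-4-[(3R,7E)-8-iodo-3,7-dimethyl-4-oxo-3-(trimethylsilyloxy)oct-7-enoyl]furan-3-yl}methyl acetate | CC(=O)OCc1c(C(=O)C[C@@](C)(O[Si](C)(C)C)C(=O)CC/C(C)=C/I)coc1[Si](C)(C)C(C)(C)C | intermediate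
19 | {2-(tert-butyldimethylsilyl)-4-[(3R,7E)-3-hydroxy-8-iodo-3,7-dimethyl-4-oxooct-7-enoyl]furan-3-yl}methyl acetate | CC(=O)OCc1c(C(=O)C[C@@](C)(O)C(=O)CC/C(C)=C/I)coc1[Si](C)(C)C(C)(C)C | intermediate
20 | {2-(tert-butyldimethylsilyl)-4-[(1S,3R,7E)-1,3-dihydroxy-8-iodo-3,7-dimethyl-4-oxooct-7-en-1-yl]furan-3-yl}methyl acetate | CC(=O)OCc1c([C@@H](O)C[C@@](C)(O)C(=O)CC/C(C)=C/I)coc1[Si](C)(C)C(C)(C)C | intermediate
21 | (1S,3R,7E)-1-[4-(acetoxymethyl)-5-(tert-butyldimethylsilyl)furan-3-yl]-3-hydroxy-8-iodo-3,7-dimethyl-4-oxooct-7-en-1-yl 2-methylprop-2-enoate | CC(=O)OCc1c([C@@H](OC(=O)C(C)=C)C[C@@](C)(O)C(=O)CC/C(C)=C/I)coc1[Si](C)(C)C(C)(C)C | intermediate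
22 | (1S,3R,7E)-3-acetoxy-1-[4-(acetoxymethyl)-5-(tert-butyldimethylsilyl)furan-3-yl]-8-iodo-3,7-dimethyl-4-oxooct-7-en-1-yl 2-methylprop-2-enoate | CC(=O)OCc1c([C@@H](OC(=O)C(C)=C)C[C@@](C)(OC(C)=O)C(=O)CC/C(C)=C/I)coc1[Si](C)(C)C(C)(C)C | intermediate
23 | tert-butyldimethylsilyl (2Z,4S,6R,10E)-6-acetoxy-2-(acetoxymethyl)-3-formyl-11-iodo-6,10-dimethyl-4-[(2-methylprop-2-enoyl)oxy]-7-oxoundeca-2,10-dienoate | CC(=O)OC/C(C(=O)O[Si](C)(C)C(C)(C)C)=C(/C=O)[C@@H](OC(=O)C(C)=C)C[C@@](C)(OC(C)=O)C(=O)CC/C(C)=C/I | intermediate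
24 | (1S,3R,7E)-3-acetoxy-1-[4-(acetoxymethyl)-2-hydroxy-5-oxo-2,5-dihydrofuran-3-yl]-8-iodo-3,7-dimethyl-4-oxooct-7-en-1-yl 2-methylprop-2-enoate (both lactol epimers) | CC(=O)OCC1=C([C@@H](OC(=O)C(C)=C)C[C@@](C)(OC(C)=O)C(=O)CC/C(C)=C/I)C(O)OC1=O | intermediate
25 | methyl (2Z,4S,6R,10E)-6-acetoxy-2-(acetoxymethyl)-3-formyl-11-iodo-6,10-dimethyl-4-[(2-methylprop-2-enoyl)oxy]-7-oxoundeca-2,10-dienoate | CC(=O)OC/C(C(=O)OC)=C(/C=O)[C@@H](OC(=O)C(C)=C)C[C@@](C)(OC(C)=O)C(=O)CC/C(C)=C/I | intermediate
26 | dichlorochromium C6 alkoxide of the ring A seco hydroxy methyl ester (6R,8S,10R; E-C4=C5; C6 cis to CO2Me on C7=C11) | C=C(C)C(=O)O[C@H]1C[C@@](C)(OC(C)=O)C(=O)CC/C(C)=C/[C@@H](O[Cr](Cl)Cl)/C1=C(/COC(C)=O)C(=O)OC | intermediate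
27 | CNP0115165.1, (6R,8S,10R)-10-acetoxy-13-acetoxy-8-methacryloyloxy-1-oxogermacra-4(E),7(11)-dien-12,6-olide | C=C(C)C(=O)O[C@H]1C[C@@](C)(OC(C)=O)C(=O)CC/C(C)=C/[C@H]2OC(=O)C(COC(C)=O)=C12 | target

**Totals.** 16 steps in all; longest linear sequence 12 steps (steps 1–5 and 10–16).

**Steps most likely to fail**

Step 16. C5 may add to the other face of the C6 aldehyde, intermolecular coupling may outrun ring closure, and divalent chromium may transfer electrons to the electron-poor ene-dicarbonyl unit. The fallback removes the reliance on substrate-controlled facial selectivity and sets out from 24. Esterification with O-tert-butyl-N,N'-diisopropylisourea should give the tert-butyl Z-formyl ester F1, whose bulky ester does not lactonise. The same CrCl2/NiCl2 closure should then give the macrocyclic allylic alcohol F2 as a C6 mixture. Dess–Martin oxidation gives the macrocyclic C6 ketone F3. Corey–Bakshi–Shibata reduction ((S)-Me-CBS oxazaborolidine, catecholborane, −78 °C) should set 6R under reagent control in the hydroxy tert-butyl ester F4. TFA in CH2Cl2 at 0 °C then cleaves the ester, and the hydroxy acid closes to 27, where the fallback rejoins the route.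

Step 11. Hydride may also be transferred to the C1 ketone, or the tertiary aldol may cleave by retro-aldol reaction in the amine–formate medium. The fallback sets out from 18, isolated by a non-acidic work-up of step 10, so that the silyl ether shields C1 and blocks the retro-aldol path. Corey–Bakshi–Shibata reduction ((R)-Me-CBS oxazaborolidine, BH3·SMe2, −30 °C) should give the 8S alcohol silyl ether F5. Methacrylic anhydride with DMAP gives the methacrylate silyl ether F6, and HF·pyridine removes the trimethylsilyl group to return to the route at 21.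

Step 14. The bulky silyl group may shift too slowly in the endoperoxide, so that it collapses without regiocontrol, or ene oxidation of the side chain may compete. The fallback sets out from 22. Protodesilylation with TFA in CH2Cl2 should give the 2-unsubstituted furan F7. Photooxygenation in the presence of a hindered base (O2, hν, rose bengal, i-Pr2NEt, CH2Cl2, −78 °C) should then remove the less hindered endoperoxide proton at C12, next to the acetoxymethyl arm, and return to the route at 24.

**Further compounds**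
F1 | step 16 | tert-butyl (2Z,4S,6R,10E)-6-acetoxy-2-(acetoxymethyl)-3-formyl-11-iodo-6,10-dimethyl-4-[(2-methylprop-2-enoyl)oxy]-7-oxoundeca-2,10-dienoate | CC(=O)OC/C(C(=O)OC(C)(C)C)=C(/C=O)[C@@H](OC(=O)C(C)=C)C[C@@](C)(OC(C)=O)C(=O)CC/C(C)=C/I
F2 | step 16 | ring A seco hydroxy tert-butyl ester, C6 epimer mixture (8S,10R; E-C4=C5) | C=C(C)C(=O)O[C@H]1C[C@@](C)(OC(C)=O)C(=O)CC/C(C)=C/C(O)/C1=C(/COC(C)=O)C(=O)OC(C)(C)C
F3 | step 16 | ring A C6 ketone tert-butyl ester (8S,10R; E-C4=C5) | C=C(C)C(=O)O[C@H]1C[C@@](C)(OC(C)=O)C(=O)CC/C(C)=C/C(=O)/C1=C(/COC(C)=O)C(=O)OC(C)(C)C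
F4 | step 16 | ring A (6R)-hydroxy tert-butyl ester (6R,8S,10R; E-C4=C5) | C=C(C)C(=O)O[C@H]1C[C@@](C)(OC(C)=O)C(=O)CC/C(C)=C/[C@@H](O)/C1=C(/COC(C)=O)C(=O)OC(C)(C)C
F5 | step 11 | {2-(tert-butyldimethylsilyl)-4-[(1S,3R,7E)-1-hydroxy-8-iodo-3,7-dimethyl-4-oxo-3-(trimethylsilyloxy)oct-7-en-1-yl]furan-3-yl}methyl acetate | CC(=O)OCc1c([C@@H](O)C[C@@](C)(O[Si](C)(C)C)C(=O)CC/C(C)=C/I)coc1[Si](C)(C)C(C)(C)C
F6 | step 11 | (1S,3R,7E)-1-[4-(acetoxymethyl)-5-(tert-butyldimethylsilyl)furan-3-yl]-8-iodo-3,7-dimethyl-4-oxo-3-(trimethylsilyloxy)oct-7-en-1-yl 2-methylprop-2-enoate | CC(=O)OCc1c([C@@H](OC(=O)C(C)=C)C[C@@](C)(O[Si](C)(C)C)C(=O)CC/C(C)=C/I)coc1[Si](C)(C)C(C)(C)C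
F7 | step 14 | (1S,3R,7E)-3-acetoxy-1-[4-(acetoxymethyl)furan-3-yl]-8-iodo-3,7-dimethyl-4-oxooct-7-en-1-yl 2-methylprop-2-enoate | CC(=O)OCc1cocc1[C@@H](OC(=O)C(C)=C)C[C@@](C)(OC(C)=O)C(=O)CC/C(C)=C/I
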